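**Retrosynthetic overview**
1. Kazinol D 22 ⇐ silyl ether 21 ⇐ bis(prenyl ether) 16 by two aromatic Claisen events in one thermolysis. The plan rests on two positional facts: ring A C5 (1,1-dimethylallyl) is ortho to O4, whose para carbon C1 carries the propyl chain; chroman C5 (prenyl) is para to O8, whose only free ortho carbon C7 is crowded by the chain on C6.
2. 16 ⇐ ortho-hydroxy ketone 12: the hydrogen-bonded O2-H stays free during double O-prenylation of O4 and O8, then drives removal of the ketone oxygen (12 to 15) and is silylated last.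
3. 12 ⇐ triol ketone 10 ⇐ chalcone 9 ⇐ chromene aldehyde 6 + acetophenone 8 (Claisen-Schmidt); one hydrogenation removes both alkenes and both benzyl groups before any prenyl group is present.
4. Ring order: both benzene rings are bought, the pyran ring is the only ring made (step 2) and is saturated in step 5; the target has no stereocentre.

Key step: step 9

Remark: ring A is numbered from the chain carbon (C1, O2, O4, C5) and the chroman in the usual way (O1, C5, chain on C6, O8); compound 1 is taken as a catalogue building block.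

**Step 1**
Reactants: 1 3-(benzyloxy)-4-hydroxybenzaldehyde; 2 3-chloro-3-methylbut-1-yne
Product: 3 3-(benzyloxy)-4-[(2-methylbut-3-yn-2-yl)oxy]benzaldehyde
Conditions: DBU, CuCl2·2H2O (cat.), MeCN, 0 °C
Reagents that add atoms: none
Why: Copper-catalysed O-propargylation of the only free phenol (copper acetylide ionising to an allenylidene that the phenoxide captures at the tertiary carbon) is the standard way to aryl 1,1-dimethylpropargyl ethers and tolerates the aldehyde.

**Step 2**
Reactants: 3 3-(benzyloxy)-4-[(2-methylbut-3-yn-2-yl)oxy]benzaldehyde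
Product: 6 8-(benzyloxy)-2,2-dimethyl-2H-chromene-6-carbaldehyde, via allenyl phenol 4 (not isolated), via ortho-quinone methide 5 (not isolated)
Conditions: PhNEt2, 190 °C
Reagents that add atoms: none
Why: Aromatic propargyl Claisen rearrangement to the only free ortho carbon gives allenyl phenol 4, a 1,5-hydrogen shift turns it into ortho-quinone methide 5, and oxa-6π electrocyclisation closes the 2,2-dimethyl-2H-pyran ring, which is the usual thermal chromene synthesis.

**Step 3**
Reactants: 7 2,4-dihydroxyacetophenone
Product: 8 1-[4-(benzyloxy)-2-hydroxyphenyl]ethan-1-one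
Conditions: BnBr, K2CO3, acetone, reflux
Reagents that add atoms: benzyl bromide, BrCc1ccccc1
Why: Williamson etherification is selective for O4 because the O2 hydroxyl is hydrogen-bonded to the ketone and barely nucleophilic under carbonate conditions.

**Step 4**
Reactants: 6 8-(benzyloxy)-2,2-dimethyl-2H-chromene-6-carbaldehyde; 8 1-[4-(benzyloxy)-2-hydroxyphenyl]ethan-1-one
Product: 9 (E)-1-[4-(benzyloxy)-2-hydroxyphenyl]-3-[8-(benzyloxy)-2,2-dimethyl-2H-chromen-6-yl]prop-2-en-1-one
Conditions: KOH (aq, 50%), EtOH, rt; then HCl (aq) to pH 3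
Reagents that add atoms: none
Why: Claisen-Schmidt condensation of the methyl ketone enolate with the non-enolisable aldehyde and E1cB dehydration should give the thermodynamic E-chalcone, whose geometry is erased in the next step.

**Step 5**
Reactants: 9 (E)-1-[4-(benzyloxy)-2-hydroxyphenyl]-3-[8-(benzyloxy)-2,2-dimethyl-2H-chromen-6-yl]prop-2-en-1-one
Product: 10 1-(2,4-dihydroxyphenyl)-3-(8-hydroxy-2,2-dimethylchroman-6-yl)propan-1-one
Conditions: H2 (1 atm), Pd/C (10%), EtOAc/EtOH, rt
Reagents that add atoms: none
Why: Heterogeneous hydrogenation saturates the enone alkene and the chromene C3-C4 alkene and hydrogenolyses both benzyl ethers, while the chelated, electron-rich aryl ketone is not reduced under neutral conditions at one atmosphere.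

**Step 6**
Reactants: 10 1-(2,4-dihydroxyphenyl)-3-(8-hydroxy-2,2-dimethylchroman-6-yl)propan-1-one; 11 prenyl bromide (1-bromo-3-methylbut-2-ene)
Product: 12 1-{2-hydroxy-4-[(3-methylbut-2-en-1-yl)oxy]phenyl}-3-{2,2-dimethyl-8-[(3-methylbut-2-en-1-yl)oxy]chroman-6-yl}propan-1-one
Conditions: K2CO3, acetone, reflux (2.3 equiv of 11)
Reagents that add atoms: prenyl bromide, CC(C)=CCBr
Why: Twofold Williamson etherification consumes two equivalents of the allylic bromide, one on each of the unchelated phenols O4 and O8, whereas the hydrogen-bonded O2 hydroxyl stays free under carbonate/acetone conditions.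

**Step 7**
Reactants: 12 1-{2-hydroxy-4-[(3-methylbut-2-en-1-yl)oxy]phenyl}-3-{2,2-dimethyl-8-[(3-methylbut-2-en-1-yl)oxy]chroman-6-yl}propan-1-one
Product: 15 2-{3-[2,2-dimethyl-8-(3-methylbut-2-en-1-yloxy)chroman-6-yl]propyl}-5-(3-methylbut-2-en-1-yloxy)phenol, via aryl ethyl carbonate 13 (not isolated), via ortho-quinone methide 14 (not isolated)
Conditions: ClCO2Et, Et3N, THF, 0 °C; then NaBH4, H2O/THF, 0 °C to rt
Reagents that add atoms: none
Why: One-pot reductive deoxygenation of an ortho-hydroxyaryl ketone, in which O-acylation gives carbonate 13, borohydride reduction of the ketone triggers carbonate transfer and loss to ortho-quinone methide 14, and a second hydride adds to 14, all without touching the prenyl ethers.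

**Step 8**
Reactants: 15 2-{3-[2,2-dimethyl-8-(3-methylbut-2-en-1-yloxy)chroman-6-yl]propyl}-5-(3-methylbut-2-en-1-yloxy)phenol
Product: 16 O2-triisopropylsilyl ether of 15 (O4,O8-bis(prenyl) ether of the chroman diarylpropane)
Conditions: iPr3SiCl, imidazole, DMF, rt
Reagents that add atoms: chlorotriisopropylsilane, CC(C)[Si](Cl)(C(C)C)C(C)C
Why: Silylation of the single free phenol with a trialkylsilyl chloride and imidazole is routine, and the bulky group then shields ring A C3.

**Step 9**
Reactants: 16 O2-triisopropylsilyl ether of 15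
Product: 21 kazinol D 2-O-triisopropylsilyl ether, via ring B C7 dienone 17 (not isolated), via ring B C5 dienone 18 (not isolated), via ring B rearranged mono ether 19 (not isolated), via ring A C5 dienone 20 (not isolated)
Conditions: Eu(fod)3 [tris(6,6,7,7,8,8,8-heptafluoro-2,2-dimethyloctane-3,5-dionato)europium] (0.2 equiv), 1,2-dichlorobenzene, argon, 80 °C then 150 °C
Reagents that add atoms: none
Why: On ring B the O8 prenyl ether, held by europium between O1 and O8, should undergo a [3,3] shift to C7 to give dienone 17 (a shift to C8a gives a non-enolisable dienone that feeds the same channel), a Cope [3,3] shift then carries the group to C5 as dienone 18 with its original connectivity restored, and enolisation gives phenol 19; on ring A a single [3,3] shift of the O4 ether to C5 gives dienone 20, whose enolisation fixes the inverted 2-methylbut-3-en-2-yl group in 21. The closest known reactions are the ortho-Claisen rearrangement of aryl prenyl ethers to ortho-(1,1-dimethylallyl)phenols and the Eu(fod)3-promoted para-Claisen-Cope transfer of prenyl groups in 5-O-prenyl flavonoids and ortho-prenyloxy aryl ketones. No ring is closed and no stereocentre remains, because the sp3 dienone carbons are transient. Two selectivities are needed: on ring B the Cope shift must outrun tautomerisation of 17, which the crowding of C7 between the tertiary allyl group and the chain on C6 and the base-free medium should secure, whereas dienone 20 has only C6-H beside it and its sole Cope exit, C1, carries the chain and cannot aromatise, so it tautomerises. On ring A the bulky silyl ether on O2 shields C3, and a C3 dienone that does form is itself crowded and can pass through the C1 dienone to 20. The upper temperature is held at 150 °C so that the new ortho-allyl phenol does not enter the abnormal Claisen course.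

**Step 10**
Reactants: 21 kazinol D 2-O-triisopropylsilyl ether
Product: 22 kazinol D
Conditions: Bu4NF, AcOH, THF, 0 °C
Reagents that add atoms: none
Why: Fluoride cleaves the aryl silyl ether at silicon under buffered conditions that leave the acid-sensitive ortho-(1,1-dimethylallyl)phenol and all three alkenes untouched.

**Compound list**
1 | 3-(benzyloxy)-4-hydroxybenzaldehyde | O=Cc1ccc(O)c(OCc2ccccc2)c1 | starting material
2 | 3-chloro-3-methylbut-1-yne | C#CC(C)(C)Cl | starting material
3 | 3-(benzyloxy)-4-[(2-methylbut-3-yn-2-yl)oxy]benzaldehyde | O=Cc1ccc(OC(C)(C)C#C)c(OCc2ccccc2)c1 | intermediate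
4 | allenyl phenol, 3-(benzyloxy)-4-hydroxy-5-(3-methylbuta-1,2-dien-1-yl)benzaldehyde (not isolated, step 2) | O=Cc1cc(C=C=C(C)C)c(O)c(OCc2ccccc2)c1 | intermediate
5 | ortho-quinone methide, 5-(benzyloxy)-3-(3-methylbut-2-en-1-ylidene)-4-oxocyclohexa-1,5-diene-1-carbaldehyde (not isolated, step 2) | O=CC1=CC(=CC=C(C)C)C(=O)C(OCc2ccccc2)=C1 | intermediate
6 | 8-(benzyloxy)-2,2-dimethyl-2H-chromene-6-carbaldehyde | O=Cc1cc(OCc2ccccc2)c2OC(C)(C)C=Cc2c1 | intermediate
7 | 2,4-dihydroxyacetophenone | CC(=O)c1ccc(O)cc1O | starting material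
8 | 1-[4-(benzyloxy)-2-hydroxyphenyl]ethan-1-one | CC(=O)c1ccc(OCc2ccccc2)cc1O | intermediate
9 | (E)-1-[4-(benzyloxy)-2-hydroxyphenyl]-3-[8-(benzyloxy)-2,2-dimethyl-2H-chromen-6-yl]prop-2-en-1-one | O=C(/C=C/c1cc(OCc2ccccc2)c2OC(C)(C)C=Cc2c1)c1ccc(OCc2ccccc2)cc1O | intermediate
10 | 1-(2,4-dihydroxyphenyl)-3-(8-hydroxy-2,2-dimethylchroman-6-yl)propan-1-one | O=C(CCc1cc(O)c2OC(C)(C)CCc2c1)c1ccc(O)cc1O | intermediate
11 | prenyl bromide (1-bromo-3-methylbut-2-ene) | CC(C)=CCBr | starting material
12 | 1-{2-hydroxy-4-[(3-methylbut-2-en-1-yl)oxy]phenyl}-3-{2,2-dimethyl-8-[(3-methylbut-2-en-1-yl)oxy]chroman-6-yl}propan-1-one | O=C(CCc1cc(OCC=C(C)C)c2OC(C)(C)CCc2c1)c1ccc(OCC=C(C)C)cc1O | intermediate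
13 | aryl ethyl carbonate of 12 at O2 (not isolated, step 7) | CCOC(=O)Oc1cc(OCC=C(C)C)ccc1C(=O)CCc1cc(OCC=C(C)C)c2OC(C)(C)CCc2c1 | intermediate
14 | ortho-quinone methide, 6-{3-[2,2-dimethyl-8-(prenyloxy)chroman-6-yl]propylidene}-3-(prenyloxy)cyclohexa-2,4-dien-1-one (not isolated, step 7) | O=C1C=C(OCC=C(C)C)C=CC1=CCCc1cc(OCC=C(C)C)c2OC(C)(C)CCc2c1 | intermediate
15 | 2-{3-[2,2-dimethyl-8-(3-methylbut-2-en-1-yloxy)chroman-6-yl]propyl}-5-(3-methylbut-2-en-1-yloxy)phenol | CC(C)=CCOc1ccc(CCCc2cc(OCC=C(C)C)c3c(c2)CCC(C)(C)O3)c(O)c1 | intermediate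
16 | O2-triisopropylsilyl ether of 15, the bis(prenyl ether) precursor | CC(C)=CCOc1ccc(CCCc2cc(OCC=C(C)C)c3c(c2)CCC(C)(C)O3)c(O[Si](C(C)C)(C(C)C)C(C)C)c1 | intermediate
17 | ring B C7 dienone, 7-(2-methylbut-3-en-2-yl)-7H-chromen-8-one form of 16 (not isolated, step 9) | O=C1C(C(C)(C)C=C)C(CCCc3ccc(OCC=C(C)C)cc3O[Si](C(C)C)(C(C)C)C(C)C)=CC2=C1OC(C)(C)CC2 | intermediate
18 | ring B C5 dienone, 5-(3-methylbut-2-en-1-yl)-5H-chromen-8-one form (not isolated, step 9) | O=C1C=C(CCCc3ccc(OCC=C(C)C)cc3O[Si](C(C)C)(C(C)C)C(C)C)C(CC=C(C)C)C2=C1OC(C)(C)CC2 | intermediate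
19 | ring B rearranged mono ether, 2,2-dimethyl-5-prenyl-6-{3-[4-(prenyloxy)-2-(triisopropylsilyloxy)phenyl]propyl}chroman-8-ol (not isolated, step 9) | CC(C)=CCOc1ccc(CCCc2cc(O)c3c(c2CC=C(C)C)CCC(C)(C)O3)c(O[Si](C(C)C)(C(C)C)C(C)C)c1 | intermediate
20 | ring A C5 dienone, 6-(2-methylbut-3-en-2-yl)cyclohexa-2,4-dien-1-one form of 19 (not isolated, step 9) | O=C1C=C(O[Si](C(C)C)(C(C)C)C(C)C)C(CCCc2cc(O)c3c(c2CC=C(C)C)CCC(C)(C)O3)=CC1C(C)(C)C=C | intermediate
21 | kazinol D 2-O-triisopropylsilyl ether | C=CC(C)(C)c1cc(CCCc2cc(O)c3c(c2CC=C(C)C)CCC(C)(C)O3)c(O[Si](C(C)C)(C(C)C)C(C)C)cc1O | intermediate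
22 | kazinol D | C=CC(C)(C)c1cc(CCCc2cc(O)c3c(c2CC=C(C)C)CCC(C)(C)O3)c(O)cc1O | target

**Step count and risks**
Total steps: 10. Longest linear sequence: 9 steps (steps 1, 2, 4, 5, 6, 7, 8, 9, 10).

Step 9. What may go wrong: on ring B the C7 dienone may tautomerise before the Cope shift, which leaves the group at C7 in inverted form. On ring A the group may settle at C3. At the temperature that ring A needs, the new ortho-allyl phenol may rearrange further or cyclise onto its alkene, or a prenyl ether may ionise and lose its group. Fallback: the two transfers are run apart and the phenols are trapped as esters. Setting out from 16, ring B alone should rearrange with Eu(fod)3 in CHCl3 at 60 °C, and mono ether 19 is isolated so that any C7 isomer can be removed there. Compound 19 is then heated in PhNEt2 with acetic anhydride at 185 °C, the anhydride-trapped ortho-Claisen rearrangement, which acetylates O8 and captures the ring A phenol as it forms, to give the 4,8-di-O-acetate of 21 F1. K2CO3 in MeOH at 0 °C should remove the two aryl acetates, and the sequence comes back to the route at 21.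

Step 7. What may go wrong: the ortho-quinone methide may tautomerise to the ortho-propenyl phenol faster than it takes up hydride, or carbonate transfer may stall at the benzylic alcohol. Fallback: deoxygenation through a hydrazone instead of a quinone methide. Setting out from 12, condensation with 4-methylbenzenesulfonohydrazide (EtOH, reflux) should give the tosylhydrazone of 12 F2. Reduction with catecholborane (CHCl3, 0 °C) and decomposition with NaOAc·3H2O at reflux should give the methylene compound, coming back to the route at 15.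

Step 6. What may go wrong: C-alkylation of the ambident ring A phenoxide next to O4, or slow etherification of the more hindered O8, which would call for forcing conditions under which the chelated O2 hydroxyl also reacts. Fallback: Mitsunobu etherification in place of phenoxide alkylation. Setting out from 10, 3-methylbut-2-en-1-ol, PPh3 and diisopropyl azodicarboxylate in THF at 0 °C should etherify the two unchelated phenols without a free phenoxide and come back to the route at 12; no new compound arises (F0).

**Further compounds**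
F1 | step 9 | 4,8-di-O-acetate of kazinol D 2-O-triisopropylsilyl ether | C=CC(C)(C)c1cc(CCCc2cc(OC(C)=O)c3c(c2CC=C(C)C)CCC(C)(C)O3)c(O[Si](C(C)C)(C(C)C)C(C)C)cc1OC(C)=O
F2 | step 7 | tosylhydrazone of 12 | Cc1ccc(cc1)S(=O)(=O)NN=C(CCc1cc(OCC=C(C)C)c2OC(C)(C)CCc2c1)c1ccc(OCC=C(C)C)cc1O
F0 | step 6 | none | none
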